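**Remark on the chemistry (assumptions).** CNP0212099.1 is taken as the single enantiomer written in the SMILES, a longipinan-11-one (locants below). Compounds 3, the two phosphoranes, (+)-Ipc2B(allyl) (the reagent derived from (−)-α-pinene) and angelic acid are taken as commercial. Intermediates 14, 16, 18 and 19 are carried as mixtures at an alkene or at centres that are erased later. The facial sense quoted for the allylboration and all selectivities are predictions from accepted models, not results.

## Analysis of the target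

Locants used throughout (tricyclo[5.4.0.0^{2,8}]undecane): cyclobutane C1–C2–C8–C7; cyclohexanone bridge C9(Me)–C10–C11(=O) from C8 to C1; cycloheptane bridge C3(OH)–C4–C5(OAng)–C6(Me)(C14H2OAc) from C2 to C7.

- The target is [(1R,2R,3R,5R,6S,7S,8S,9R)-6-(acetoxymethyl)-3-hydroxy-2,6,9-trimethyl-11-oxotricyclo[5.4.0.0^{2,8}]undecan-5-yl] (Z)-2-methylbut-2-enoate.
- The cyclobutane is bridged across both diagonals: C1/C8 by three carbons (a bicyclo[3.1.1]heptan-2-one) and C2/C7 by four carbons (a bicyclo[4.1.1]octane). A direct [2+2] of two alkenes would therefore need an eleven-membered ring.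
- Four contiguous stereocentres sit on the four-membered ring and are locked by the ring system. C2 is quaternary, with its methyl syn to the C9–C11 bridge and C3 anti. The C9 methyl is anti to the C2 bridge.
- On the seven-membered ring, O3 and C14 lie on the face toward C1, while O5 and the C6 methyl lie on the face toward C8.
- Around C2/C7 the core is almost mirror-symmetric (C1 against C8, C11 against C9). The core therefore cannot relay stereochemistry to C3, C5 or C6; these must come from a reagent (C3) and from relays inside the seven-membered ring (C6 from O3, C5 from C14).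
- C6 is quaternary and neopentyl to both neighbours, and C7–H sits in a cleft that only small reagents reach.
- Sensitive features:
  - the angelate isomerises to the tiglate with base or nucleophiles;
  - the 1,3-related acetate, angelate and free hydroxyl can exchange acyl groups;
  - any C7 carbonyl or C7 alkoxide next to a C11 ketone would open the four-membered ring by retro-Claisen or retro-aldol cleavage.

## Retrosynthetic reasoning

**26 back to 23 (ester endgame).** The three oxygen functions are differentiated by timing. O3 stays silylated from the start, the primary C14–OH is acetylated (24), and the only remaining hydroxyl (C5) is angeloylated last but one (25). No protecting-group exchange is needed, and the angelate meets only a fluoride deprotection.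

**23 back to 20 (C5).** The C5 carbinol is cut back to the C5 ketone 22. The forward reduction must deliver hydride from the face that carries C14, which an intramolecular delivery from the C14 hydroxyl secures. 22 comes from β-keto ester 20 by reducing the ester while both ketones are masked in the flask (21).

**20 back to 19 (C6).** The C6 methyl is cut from the cyclic β-keto ester 19. The ester carbon is the future C14, so the quaternary centre is made by C-methylation of a stabilised enolate inside the ring, where the O3 silyl ether can differentiate the faces.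

**19 back to 15 (C5–C6, seven-membered ring).** The C5–C6 bond is cut as an aldol. Forward, the nucleophile must be generated only at C6 and the electrophile only at C5. An α-bromo ester (16) and an aldehyde unveiled by ozonolysis (17) meet in an intramolecular Reformatsky reaction (18), and oxidation gives 19. The same ozonolysis turns the C11 methylidene into the C11 ketone, so no separate step is spent on it.

**15 back to 13 (C6–C7).** C6 is attached to the C7 ketone of 13 by olefination (14) and conjugate reduction (15). A C6–C7 double bond inside the closed seven-membered ring would be anti-Bredt, so this bond is made before ring closure. The face of C7 toward C2 is blocked by C3, so hydrogen can only enter syn to the C9–C11 bridge. That puts the new arm next to C3, where the ring needs it.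

**13 back to 10 (key disconnection).** Both C1–C2 and C7–C8 are cut. This opens the cyclobutane and the six-membered ring at once and leads to the acyclic trienoic acid 10, via acid chloride 11 and vinylketene 12. The forward step is an intramolecular crossed ketene–alkene [2+2]. It was chosen because the quaternary C2 then comes from the geometry of a trisubstituted alkene, and C1, C2 and C8 are set together from the single bought centre C9. Cutting C1–C7 or C2–C8 instead would leave a 6–7 bicycle with most stereocentres still to make.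

**10 back to 7 (C3).** The C3 carbinol and the C4–C5 unit are cut as an asymmetric allylation of enal 7 (giving 8, then 9). The vinyl group is an inert, non-acidic precursor of the C5 aldehyde.

**7 back to 1 and 3.** The (E)-enal 7 comes from aldehyde 6 by a stabilised Wittig reaction. 6 comes from diester 5 by selective reduction of the methyl ester. 5 comes from an sp3–sp2 cross-coupling of the zinc reagent 4, made from bromo ester 3 (C9 bought), with enol triflate 2, made from β-keto ester 1.

## Alternatives that were turned down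

Alternative 1: the textbook route, closing the cyclobutane last at C1–C7.
- Disconnection and key step: intramolecular 4-exo-tet alkylation of the C11 ketone enolate in the 6–7-fused keto mesylate A1.
- Why turned down:
  - the leaving group sits on C7, flanked by the quaternary C6 and the ring-fusion carbon C8, so the displacement is neopentyl-like and competes with elimination;
  - the enolate can also form toward C10;
  - A1 needs seven stereocentres, including an inverted C7 carbinol, on a flexible bicycle before the key step, which itself makes one bond and no new stereocentre beyond the forced ones.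

Alternative 2: transannular enone–alkene [2+2] photocycloaddition.
- Disconnection and key step: C1–C7 and C2–C8 formed together in the cycloundecadienone A2.
- Why turned down:
  - the eleven-membered ring with the quaternary C6 and three stereocentres is no simpler to make than the target;
  - the excited enone should bond C1 to C8 first (five-membered ring, rule of five), giving the straight adduct with C1–C8/C2–C7 instead of the crossed cyclobutane;
  - E/Z photoisomerisation in the macrocycle removes the stereochemical link between alkene geometry and C2.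

Alternative 3: ring contraction to the cyclobutane.
- Disconnection and key step: photochemical Wolff rearrangement of the bicyclo[4.2.1]nonane α-diazoketone A3 to the bicyclo[4.1.1]octane ester A4, followed by Dieckmann-type closure of the six-membered ring onto the C1 ester.
- Why turned down:
  - A3 is a bridged bicycle with five stereocentres and the quaternary C6 for which no short, stereocontrolled entry is apparent;
  - the contraction gives the C1 ester without control of its orientation relative to the C8 side chain;
  - three further C–C bond formations and a decarboxylation remain after the key step.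

Key step: step 8

## Route

Step 1
Reactants: 1 tert-butyl 3-oxobutanoate
Product: 2 tert-butyl (2E)-3-{[(trifluoromethyl)sulfonyl]oxy}but-2-enoate
Conditions: Tf2O, aq. Me4NOH, hexanes, 5 °C
Reagents that add atoms: trifluoromethanesulfonic anhydride, O=S(=O)(OS(=O)(=O)C(F)(F)F)C(F)(F)F
Why: O-Triflation of the β-keto ester enolate; with the non-chelating ammonium counter-ion the extended enolate should give the (E)-enol triflate (OTf trans to the ester), which later places the C11 methyl cis to the carboxyl.

Step 2
Reactants: 3 methyl (2S)-3-bromo-2-methylpropanoate; 2 tert-butyl (2E)-3-{[(trifluoromethyl)sulfonyl]oxy}but-2-enoate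
Product: 5 1-tert-butyl 6-methyl (2E,5R)-3,5-dimethylhex-2-enedioate, via alkylzinc bromide 4 (not isolated)
Conditions: Zn dust (I2-activated), DMA, 40 °C; then 2, Pd(PPh3)4 (5 mol%), THF, 50 °C
Reagents that add atoms: none
Why: Zinc insertion gives a configurationally stable β-ester alkylzinc; Negishi sp3–sp2 coupling with the enol triflate proceeds with retention of alkene geometry and does not touch the bought C9 centre.

Step 3
Reactants: 5 1-tert-butyl 6-methyl (2E,5R)-3,5-dimethylhex-2-enedioate
Product: 6 tert-butyl (2E,5R)-3,5-dimethyl-6-oxohex-2-enoate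
Conditions: DIBAL-H (1.05 equiv), CH2Cl2, −78 °C; Rochelle salt
Reagents that add atoms: none
Why: Partial reduction of the saturated methyl ester through its tetrahedral aluminate at −78 °C; the conjugated, β,β-disubstituted tert-butyl ester is far less electrophilic and should survive one equivalent of hydride.

Step 4
Reactants: 6 tert-butyl (2E,5R)-3,5-dimethyl-6-oxohex-2-enoate
Product: 7 tert-butyl (2E,5R,6E)-3,5,7-trimethyl-8-oxoocta-2,6-dienoate
Conditions: Ph3P=C(Me)CHO, toluene, 90 °C
Reagents that add atoms: 2-(triphenyl-λ5-phosphanylidene)propanal, CC(C=O)=P(c1ccccc1)(c1ccccc1)c1ccccc1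
Why: Wittig olefination with a formyl-stabilised ylide gives the (E)-2-methyl enal (C3 trans to C9, methyl cis to C9); the neutral conditions should not epimerise the α-stereocentre.

Step 5
Reactants: 7 tert-butyl (2E,5R,6E)-3,5,7-trimethyl-8-oxoocta-2,6-dienoate
Product: 8 tert-butyl (2E,5R,6E,8R)-8-hydroxy-3,5,7-trimethylundeca-2,6,10-trienoate
Conditions: (+)-Ipc2B(allyl), Et2O, −78 °C; then NaOH, H2O2
Reagents that add atoms: (+)-B-allyldiisopinocampheylborane, C=CCB([C@H]1C[C@H]2C[C@@H]([C@@H]1C)C2(C)C)[C@H]1C[C@H]2C[C@@H]([C@@H]1C)C2(C)C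
Why: Brown allylation through a closed chair transition state under reagent control; this antipode attacks the Re face of the enal, which corresponds to (R) at C3, and the remote C9 centre exerts no meaningful bias.

Step 6
Reactants: 8 tert-butyl (2E,5R,6E,8R)-8-hydroxy-3,5,7-trimethylundeca-2,6,10-trienoate
Product: 9 tert-butyl (2E,5R,6E,8R)-8-[(tert-butyldimethylsilyl)oxy]-3,5,7-trimethylundeca-2,6,10-trienoate
Conditions: TBSCl, imidazole, DMF, 23 °C
Reagents that add atoms: tert-butyldimethylsilyl chloride, C[Si](C)(Cl)C(C)(C)C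
Why: Standard silylation of the allylic alcohol; the bulky silyl ether protects O3 until the last step and later serves as the steric control element for C6.

Step 7
Reactants: 9 tert-butyl (2E,5R,6E,8R)-8-[(tert-butyldimethylsilyl)oxy]-3,5,7-trimethylundeca-2,6,10-trienoate
Product: 10 (2E,5R,6E,8R)-8-[(tert-butyldimethylsilyl)oxy]-3,5,7-trimethylundeca-2,6,10-trienoic acid
Conditions: TMSOTf, 2,6-lutidine, CH2Cl2, 0 °C; then pH 7 buffer
Reagents that add atoms: none
Why: Silyl triflate-mediated cleavage of the tert-butyl ester (loss of isobutene, then hydrolysis of the silyl ester) avoids both basic hydrolysis and protic acid, which would endanger the allylic silyl ether.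

Step 8
Reactants: 10 (2E,5R,6E,8R)-8-[(tert-butyldimethylsilyl)oxy]-3,5,7-trimethylundeca-2,6,10-trienoic acid
Product: 13 7-[(1R)-1-[(tert-butyldimethylsilyl)oxy]but-3-en-1-yl]-4,7-dimethyl-2-methylidenebicyclo[3.1.1]heptan-6-one, via acid chloride 11 (not isolated), via vinylketene 12 (not isolated)
Conditions: 1-chloro-N,N,2-trimethylprop-1-en-1-amine, CH2Cl2, 0 °C; then slow addition to Et3N, toluene, 110 °C, high dilution
Reagents that add atoms: none
Why: Dehydrochlorination of 11 at the C11 methyl (cis to COCl in the 2E isomer) gives vinylketene 12, which undergoes an intramolecular thermal, asynchronous ketene–alkene [2+2] cycloaddition across C8=C2. The closest known reaction type is the crossed intramolecular cycloaddition of vinylketenes from 3-methyl-2,6-dienoyl chlorides to 7,7-disubstituted 2-methylidenebicyclo[3.1.1]heptan-6-ones. The electrophilic ketene carbon C7 bonds to the less substituted alkene carbon C8 while positive charge builds at the tertiary C2, and C1 then closes onto C2; the six-membered ring C1–C11–C10–C9–C8–C2 forms in this crossed six-membered closure and the cyclobutanone C1–C2–C8–C7 is completed, instead of the bicyclo[3.2.0] mode. The addition is suprafacial on the alkene, so the (E)-geometry places the C2 methyl (cis to C9 in 10) syn to the C9–C11 bridge and the C3 chain anti; C1 and C8 are cis by necessity as bridgeheads. The absolute sense is relayed from C9: in the product-like transition state C10 lies near the alkene plane and the C9 methyl takes the outside position, avoiding the developing syn-pentane contact with the C2 methyl, which gives the 9-methyl anti to the C2 bridge. The step needs crossed regioselectivity (secured by the trisubstituted alkene), deprotonation at the methyl and not at C10 (secured by the 2E geometry) and C9-controlled facial selectivity; slow addition at high dilution suppresses ketene dimerisation. The terminal vinyl group is too remote and too poor a ketenophile to compete. In the target numbering 13 carries the C7 ketone, the C11 methylidene and C1, C2, C8 and C9 as in 26.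

Step 9
Reactants: 13 7-[(1R)-1-[(tert-butyldimethylsilyl)oxy]but-3-en-1-yl]-4,7-dimethyl-2-methylidenebicyclo[3.1.1]heptan-6-one
Product: 14 methyl 2-{7-[(1R)-1-[(tert-butyldimethylsilyl)oxy]but-3-en-1-yl]-4,7-dimethyl-2-methylidenebicyclo[3.1.1]heptan-6-ylidene}acetate (alkene isomers at C7=C6)
Conditions: Ph3P=CHCO2Me, toluene, 110 °C
Reagents that add atoms: methyl (triphenyl-λ5-phosphanylidene)acetate, COC(=O)C=P(c1ccccc1)(c1ccccc1)c1ccccc1
Why: Wittig olefination; cyclobutanones are unusually electrophilic because addition relieves angle strain, so a stabilised ylide should suffice, and the non-basic conditions leave the β,γ-unsaturated ketone alone; the C7=C6 geometry is irrelevant.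

Step 10
Reactants: 14 methyl 2-{7-[(1R)-1-[(tert-butyldimethylsilyl)oxy]but-3-en-1-yl]-4,7-dimethyl-2-methylidenebicyclo[3.1.1]heptan-6-ylidene}acetate
Product: 15 methyl 2-{7-[(1R)-1-[(tert-butyldimethylsilyl)oxy]but-3-en-1-yl]-4,7-dimethyl-2-methylidenebicyclo[3.1.1]heptan-6-yl}acetate (C7–H syn to the C9–C11 bridge)
Conditions: Mg, MeOH, 0 → 23 °C
Reagents that add atoms: none
Why: Dissolving-metal conjugate reduction is selective for the enoate over the isolated alkenes; C7 is protonated on the face syn to the C9–C11 bridge because the other face is blocked by C3 on C2, so the CH2CO2Me arm ends anti to the bridge, beside C3, as the seven-membered ring requires.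

Step 11
Reactants: 15 methyl 2-{7-[(1R)-1-[(tert-butyldimethylsilyl)oxy]but-3-en-1-yl]-4,7-dimethyl-2-methylidenebicyclo[3.1.1]heptan-6-yl}acetate
Product: 16 methyl 2-bromo-2-{7-[(1R)-1-[(tert-butyldimethylsilyl)oxy]but-3-en-1-yl]-4,7-dimethyl-2-methylidenebicyclo[3.1.1]heptan-6-yl}acetate (both C6 epimers)
Conditions: LDA, THF, −78 °C; then CBr4
Reagents that add atoms: tetrabromomethane, BrC(Br)(Br)Br
Why: The ester α-position is the only acidic site, so the lithium enolate forms regiospecifically at C6 and is brominated by electrophilic bromine transfer; this fixes where the nucleophile of the ring closure will be generated.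

Step 12
Reactants: 16 methyl 2-bromo-2-{7-[(1R)-1-[(tert-butyldimethylsilyl)oxy]but-3-en-1-yl]-4,7-dimethyl-2-methylidenebicyclo[3.1.1]heptan-6-yl}acetate
Product: 17 methyl 2-bromo-2-{7-[(1R)-1-[(tert-butyldimethylsilyl)oxy]-3-oxopropyl]-4,7-dimethyl-2-oxobicyclo[3.1.1]heptan-6-yl}acetate
Conditions: O3, CH2Cl2/MeOH, −78 °C; then Me2S
Reagents that add atoms: ozone, [O-][O+]=O
Why: Ozonolysis cleaves both alkenes in one operation, giving the C11 ketone from the methylidene and the C5 aldehyde from the vinyl group; bromide, ester and silyl ether are inert to ozone.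

Step 13
Reactants: 17 methyl 2-bromo-2-{7-[(1R)-1-[(tert-butyldimethylsilyl)oxy]-3-oxopropyl]-4,7-dimethyl-2-oxobicyclo[3.1.1]heptan-6-yl}acetate
Product: 18 methyl 3-[(tert-butyldimethylsilyl)oxy]-5-hydroxy-2,9-dimethyl-11-oxotricyclo[5.4.0.0^{2,8}]undecane-6-carboxylate (diastereomers at C5 and C6)
Conditions: SmI2, THF, −78 °C, slow addition, high dilution
Reagents that add atoms: none
Why: Samarium(II) reduces the α-bromo ester much faster than aldehyde or ketone and so generates the enolate only at C6; the intramolecular Reformatsky addition to the C5 aldehyde closes the seven-membered ring, helped by the two arms held parallel on the cyclobutane; the new C5 and C6 centres are erased in the next two steps.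

Step 14
Reactants: 18 methyl 3-[(tert-butyldimethylsilyl)oxy]-5-hydroxy-2,9-dimethyl-11-oxotricyclo[5.4.0.0^{2,8}]undecane-6-carboxylate
Product: 19 methyl 3-[(tert-butyldimethylsilyl)oxy]-2,9-dimethyl-5,11-dioxotricyclo[5.4.0.0^{2,8}]undecane-6-carboxylate
Conditions: Dess–Martin periodinane, NaHCO3, CH2Cl2, 23 °C
Reagents that add atoms: none
Why: Mild, non-basic oxidation of the secondary alcohol to the β-keto ester; both diastereomers of 18 converge on one compound.

Step 15
Reactants: 19 methyl 3-[(tert-butyldimethylsilyl)oxy]-2,9-dimethyl-5,11-dioxotricyclo[5.4.0.0^{2,8}]undecane-6-carboxylate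
Product: 20 methyl 3-[(tert-butyldimethylsilyl)oxy]-2,6,9-trimethyl-5,11-dioxotricyclo[5.4.0.0^{2,8}]undecane-6-carboxylate (6-Me on the C8 face, ester on the C1 face)
Conditions: MeI, K2CO3, acetone, 0 → 23 °C
Reagents that add atoms: iodomethane, CI
Why: C-Alkylation of the cyclic β-keto ester enolate creates the quaternary C6; iodomethane should approach the planar enolate on the face opposite the bulky O3 silyl ether (a 1,4-relationship across the ring), since the cyclobutane core itself offers almost no bias; the weak base does not enolise C4 or C10.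

Step 16
Reactants: 20 methyl 3-[(tert-butyldimethylsilyl)oxy]-2,6,9-trimethyl-5,11-dioxotricyclo[5.4.0.0^{2,8}]undecane-6-carboxylate
Product: 22 3-[(tert-butyldimethylsilyl)oxy]-6-(hydroxymethyl)-2,6,9-trimethyltricyclo[5.4.0.0^{2,8}]undecane-5,11-dione, via bis(trimethylsilyl) dienol ether 21 (not isolated)
Conditions: TMSOTf, Et3N, CH2Cl2, 0 °C; then DIBAL-H, −78 → −40 °C; then 10% aq. citric acid, THF, 0 °C
Reagents that add atoms: none
Why: Soft enolisation masks both ketones as silyl enol ethers (C5 toward C4, C11 toward C10; C1 and C6 cannot enolise), the hindered ester is then reduced by the aluminium hydride, and mild acid returns the ketones without retro-aldol loss of C14.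

Step 17
Reactants: 22 3-[(tert-butyldimethylsilyl)oxy]-6-(hydroxymethyl)-2,6,9-trimethyltricyclo[5.4.0.0^{2,8}]undecane-5,11-dione
Product: 23 3-[(tert-butyldimethylsilyl)oxy]-5-hydroxy-6-(hydroxymethyl)-2,6,9-trimethyltricyclo[5.4.0.0^{2,8}]undecan-11-one (all centres as in 26)
Conditions: Me4NBH(OAc)3, MeCN/AcOH, −30 °C
Reagents that add atoms: none
Why: Evans–Saksena reduction: the C14 hydroxyl binds boron and delivers hydride through a six-membered transition state to the C5 carbonyl from the face that carries C14, so O5 ends trans to C14 and cis to the C6 methyl; the undirected C11 ketone should not be reduced by this mild reagent.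

Step 18
Reactants: 23 3-[(tert-butyldimethylsilyl)oxy]-5-hydroxy-6-(hydroxymethyl)-2,6,9-trimethyltricyclo[5.4.0.0^{2,8}]undecan-11-one
Product: 24 {3-[(tert-butyldimethylsilyl)oxy]-5-hydroxy-2,6,9-trimethyl-11-oxotricyclo[5.4.0.0^{2,8}]undecan-6-yl}methyl acetate
Conditions: AcCl, 2,4,6-collidine, CH2Cl2, −78 °C
Reagents that add atoms: acetyl chloride, CC(Cl)=O
Why: Kinetic acylation of the primary hydroxyl in the presence of the neopentyl secondary C5 hydroxyl; the hindered base and low temperature suppress diacetylation and acyl migration.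

Step 19
Reactants: 24 {3-[(tert-butyldimethylsilyl)oxy]-5-hydroxy-2,6,9-trimethyl-11-oxotricyclo[5.4.0.0^{2,8}]undecan-6-yl}methyl acetate
Product: 25 6-(acetoxymethyl)-3-[(tert-butyldimethylsilyl)oxy]-2,6,9-trimethyl-11-oxotricyclo[5.4.0.0^{2,8}]undecan-5-yl (2Z)-2-methylbut-2-enoate
Conditions: angelic acid, 2,4,6-trichlorobenzoyl chloride, Et3N, toluene, 23 °C; then 24, 80 °C
Reagents that add atoms: angelic acid, C/C=C(/C)C(=O)O
Why: Yamaguchi-type mixed-anhydride acylation without a nucleophilic catalyst is the usual way to angeloylate hindered secondary alcohols with little Z to E isomerisation; O5 is the only free hydroxyl.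

Step 20
Reactants: 25 6-(acetoxymethyl)-3-[(tert-butyldimethylsilyl)oxy]-2,6,9-trimethyl-11-oxotricyclo[5.4.0.0^{2,8}]undecan-5-yl (2Z)-2-methylbut-2-enoate
Product: 26 [(1R,2R,3R,5R,6S,7S,8S,9R)-6-(acetoxymethyl)-3-hydroxy-2,6,9-trimethyl-11-oxotricyclo[5.4.0.0^{2,8}]undecan-5-yl] (2Z)-2-methylbut-2-enoate
Conditions: HF·pyridine, THF, 0 → 23 °C
Reagents that add atoms: none
Why: Fluoride-mediated desilylation under buffered, weakly acidic conditions; both esters, the ketone and the Z-alkene are stable, and acyl migration is slow without base.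

## Compound list

1 | tert-butyl 3-oxobutanoate | CC(=O)CC(=O)OC(C)(C)C | starting material
2 | tert-butyl (2E)-3-{[(trifluoromethyl)sulfonyl]oxy}but-2-enoate | CC(C)(C)OC(=O)/C=C(\C)OS(=O)(=O)C(F)(F)F | intermediate
3 | methyl (2S)-3-bromo-2-methylpropanoate | BrC[C@H](C(=O)OC)C | starting material
4 | [(2S)-3-methoxy-2-methyl-3-oxopropyl]zinc bromide | Br[Zn]C[C@H](C(=O)OC)C | intermediate
5 | 1-tert-butyl 6-methyl (2E,5R)-3,5-dimethylhex-2-enedioate | CC(C)(C)OC(=O)/C=C(\C)C[C@H](C(=O)OC)C | intermediate
6 | tert-butyl (2E,5R)-3,5-dimethyl-6-oxohex-2-enoate | CC(C)(C)OC(=O)/C=C(\C)C[C@H](C=O)C | intermediate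
7 | tert-butyl (2E,5R,6E)-3,5,7-trimethyl-8-oxoocta-2,6-dienoate | CC(C)(C)OC(=O)/C=C(\C)C[C@H](/C=C(\C)C=O)C | intermediate
8 | tert-butyl (2E,5R,6E,8R)-8-hydroxy-3,5,7-trimethylundeca-2,6,10-trienoate | CC(C)(C)OC(=O)/C=C(\C)C[C@H](/C=C(\C)[C@H](O)CC=C)C | intermediate
9 | tert-butyl (2E,5R,6E,8R)-8-[(tert-butyldimethylsilyl)oxy]-3,5,7-trimethylundeca-2,6,10-trienoate | CC(C)(C)OC(=O)/C=C(\C)C[C@H](/C=C(\C)[C@H](O[Si](C)(C)C(C)(C)C)CC=C)C | intermediate
10 | (2E,5R,6E,8R)-8-[(tert-butyldimethylsilyl)oxy]-3,5,7-trimethylundeca-2,6,10-trienoic acid | OC(=O)/C=C(\C)C[C@H](/C=C(\C)[C@H](O[Si](C)(C)C(C)(C)C)CC=C)C | intermediate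
11 | (2E,5R,6E,8R)-8-[(tert-butyldimethylsilyl)oxy]-3,5,7-trimethylundeca-2,6,10-trienoyl chloride | ClC(=O)/C=C(\C)C[C@H](/C=C(\C)[C@H](O[Si](C)(C)C(C)(C)C)CC=C)C | intermediate
12 | (5R,6E,8R)-8-[(tert-butyldimethylsilyl)oxy]-5,7-dimethyl-3-methylideneundeca-1,6,10-trien-1-one (vinylketene) | O=C=CC(=C)C[C@H](/C=C(\C)[C@H](O[Si](C)(C)C(C)(C)C)CC=C)C | intermediate
13 | 7-[(1R)-1-[(tert-butyldimethylsilyl)oxy]but-3-en-1-yl]-4,7-dimethyl-2-methylidenebicyclo[3.1.1]heptan-6-one (target locants: C7 ketone, C11 methylidene; C1, C2, C8, C9 as in 26) | C=CC[C@@H](O[Si](C)(C)C(C)(C)C)[C@]2(C)[C@@H]3C(=O)[C@H]2C(=C)C[C@H]3C | intermediate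
14 | methyl 2-{7-[(1R)-1-[(tert-butyldimethylsilyl)oxy]but-3-en-1-yl]-4,7-dimethyl-2-methylidenebicyclo[3.1.1]heptan-6-ylidene}acetate (C7=C6 isomers) | C=CC[C@@H](O[Si](C)(C)C(C)(C)C)[C@]2(C)[C@@H]3C(=CC(=O)OC)[C@H]2C(=C)C[C@H]3C | intermediate
15 | methyl 2-{7-[(1R)-1-[(tert-butyldimethylsilyl)oxy]but-3-en-1-yl]-4,7-dimethyl-2-methylidenebicyclo[3.1.1]heptan-6-yl}acetate (C7 as in 26) | C=CC[C@@H](O[Si](C)(C)C(C)(C)C)[C@]2(C)[C@@H]3[C@H](CC(=O)OC)[C@H]2C(=C)C[C@H]3C | intermediate
16 | methyl 2-bromo-2-{7-[(1R)-1-[(tert-butyldimethylsilyl)oxy]but-3-en-1-yl]-4,7-dimethyl-2-methylidenebicyclo[3.1.1]heptan-6-yl}acetate (C6 epimers) | C=CC[C@@H](O[Si](C)(C)C(C)(C)C)[C@]2(C)[C@@H]3[C@H](C(Br)C(=O)OC)[C@H]2C(=C)C[C@H]3C | intermediate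
17 | methyl 2-bromo-2-{7-[(1R)-1-[(tert-butyldimethylsilyl)oxy]-3-oxopropyl]-4,7-dimethyl-2-oxobicyclo[3.1.1]heptan-6-yl}acetate | O=CC[C@@H](O[Si](C)(C)C(C)(C)C)[C@]2(C)[C@@H]3[C@H](C(Br)C(=O)OC)[C@H]2C(=O)C[C@H]3C | intermediate
18 | methyl 3-[(tert-butyldimethylsilyl)oxy]-5-hydroxy-2,9-dimethyl-11-oxotricyclo[5.4.0.0^{2,8}]undecane-6-carboxylate (C5, C6 mixtures; other centres as in 26) | OC1C[C@@H](O[Si](C)(C)C(C)(C)C)[C@]2(C)[C@@H]3[C@@H]([C@H]2C(=O)C[C@H]3C)C1C(=O)OC | intermediate
19 | methyl 3-[(tert-butyldimethylsilyl)oxy]-2,9-dimethyl-5,11-dioxotricyclo[5.4.0.0^{2,8}]undecane-6-carboxylate | O=C1C[C@@H](O[Si](C)(C)C(C)(C)C)[C@]2(C)[C@@H]3[C@@H]([C@H]2C(=O)C[C@H]3C)C1C(=O)OC | intermediate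
20 | methyl 3-[(tert-butyldimethylsilyl)oxy]-2,6,9-trimethyl-5,11-dioxotricyclo[5.4.0.0^{2,8}]undecane-6-carboxylate (C6 as in 26) | O=C1C[C@@H](O[Si](C)(C)C(C)(C)C)[C@]2(C)[C@@H]3[C@@H]([C@H]2C(=O)C[C@H]3C)[C@@]1(C)C(=O)OC | intermediate
21 | bis(trimethylsilyl) dienol ether of 20 (C4=C5–OTMS and C10=C11–OTMS) | C[Si](C)(C)OC1=C[C@@H](O[Si](C)(C)C(C)(C)C)[C@]2(C)[C@@H]3[C@@H]([C@H]2C(O[Si](C)(C)C)=C[C@H]3C)[C@@]1(C)C(=O)OC | intermediate
22 | 3-[(tert-butyldimethylsilyl)oxy]-6-(hydroxymethyl)-2,6,9-trimethyltricyclo[5.4.0.0^{2,8}]undecane-5,11-dione | O=C1C[C@@H](O[Si](C)(C)C(C)(C)C)[C@]2(C)[C@@H]3[C@@H]([C@H]2C(=O)C[C@H]3C)[C@@]1(C)CO | intermediate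
23 | 3-[(tert-butyldimethylsilyl)oxy]-5-hydroxy-6-(hydroxymethyl)-2,6,9-trimethyltricyclo[5.4.0.0^{2,8}]undecan-11-one | O[C@@H]1C[C@@H](O[Si](C)(C)C(C)(C)C)[C@]2(C)[C@@H]3[C@@H]([C@H]2C(=O)C[C@H]3C)[C@@]1(C)CO | intermediate
24 | {3-[(tert-butyldimethylsilyl)oxy]-5-hydroxy-2,6,9-trimethyl-11-oxotricyclo[5.4.0.0^{2,8}]undecan-6-yl}methyl acetate | O[C@@H]1C[C@@H](O[Si](C)(C)C(C)(C)C)[C@]2(C)[C@@H]3[C@@H]([C@H]2C(=O)C[C@H]3C)[C@@]1(C)COC(C)=O | intermediate
25 | 6-(acetoxymethyl)-3-[(tert-butyldimethylsilyl)oxy]-2,6,9-trimethyl-11-oxotricyclo[5.4.0.0^{2,8}]undecan-5-yl (2Z)-2-methylbut-2-enoate | C/C=C(/C)C(=O)O[C@@H]1C[C@@H](O[Si](C)(C)C(C)(C)C)[C@]2(C)[C@@H]3[C@@H]([C@H]2C(=O)C[C@H]3C)[C@@]1(C)COC(C)=O | intermediate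
26 | [(1R,2R,3R,5R,6S,7S,8S,9R)-6-(acetoxymethyl)-3-hydroxy-2,6,9-trimethyl-11-oxotricyclo[5.4.0.0^{2,8}]undecan-5-yl] (2Z)-2-methylbut-2-enoate (CNP0212099.1) | C/C=C(/C)C(=O)O[C@@H]1C[C@@H](O)[C@]2(C)[C@@H]3[C@@H]([C@H]2C(=O)C[C@H]3C)[C@@]1(C)COC(C)=O | target

## Step count and least certain steps

Total step count: 20. Longest linear sequence: 20 steps (steps 1–20, counted from β-keto ester 1); the bought bromo ester 3 enters at step 2, so the route is linear apart from that one convergence.

**Step 8 (key step).** Most likely to go wrong: ketene dimerisation or oligomerisation outrunning the cycloaddition, because the alkene is slightly deactivated by the allylic silyl ether. Also possible are competing deprotonation at C10 (leading to the endocyclic diene ketene and a regioisomeric skeleton) and incomplete facial control by C9. Fallback, from 10 back to 13: couple 10 with pyrrolidine to the pyrrolidine amide F1; activate it with triflic anhydride and 2,4,6-collidine in hot 1,2-dichloroethane. The resulting vinyl keteniminium ion cannot dimerise and adds stepwise to C8=C2 with the same polarity, giving the cyclobutaniminium triflate F2. Aqueous bicarbonate hydrolysis of F2 returns ketone 13.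

**Step 9.** Most likely to go wrong: very slow or incomplete olefination, because the C7 carbonyl can only be approached from the face syn to the C9–C11 bridge and the ylide is bulky. Fallback, from 13 back to 14: add the small Reformatsky reagent from methyl bromoacetate and zinc to the ketone to give the tertiary β-hydroxy ester F3. Dehydrate F3 with the Burgess reagent; elimination can only go toward C6, since C1 and C8 are bridgeheads, and gives 14.

**Step 15.** Most likely to go wrong: poor facial selectivity in the methylation, because the only control element is the O3 silyl ether in a 1,4-relationship to C6; β-elimination of the silyloxy group on prolonged base contact is a lesser concern. Fallback, from 15 back to 20, which makes C6 under tether control instead of steric control: the ester enolate of 15 is methylated (LDA, MeI) to the α-methyl ester F4, and the enolate of F4 is brominated (LDA, CBr4) to the tertiary bromide F5. Removal of the silyl group and lactonisation onto O3 (HF·pyridine, then cat. TsOH, toluene, 80 °C) gives the seven-membered bromo lactone F6, and ozonolysis of both alkenes gives the lactone keto aldehyde F7. A samarium diiodide-mediated Reformatsky reaction then closes the C5–C6 bond to the bridged hydroxy lactone F8, in which the lactone forces C14 onto the same face as O3. Oxidation with Dess–Martin periodinane gives the bridged keto lactone F9, acid-catalysed methanolysis opens the lactone to the hydroxy keto ester F10, and silylation of O3 (TBSOTf, 2,6-lutidine) reaches 20.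

**Step 19.** Most likely to go wrong: slow acylation of the neopentyl C5 hydroxyl, so that the long heating causes Z to E isomerisation of the angeloyl unit or migration of the neighbouring acetate. Fallback, from 24 back to 25: esterify 24 with 2-[bis(2,2,2-trifluoroethoxy)phosphoryl]propanoic acid (DCC, DMAP) to the phosphonopropionate ester F11. Then build the Z-alkene on the substrate by Still–Gennari olefination with acetaldehyde (KHMDS, 18-crown-6, THF, −78 °C); one equivalent of base deprotonates only the phosphonate, and the product is 25.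

## Further compounds

F1 | step 8 | pyrrolidine amide of 10, (2E,5R,6E,8R)-8-[(tert-butyldimethylsilyl)oxy]-3,5,7-trimethyl-1-(pyrrolidin-1-yl)undeca-2,6,10-trien-1-one | O=C(/C=C(\C)C[C@H](/C=C(\C)[C@H](O[Si](C)(C)C(C)(C)C)CC=C)C)N1CCCC1
F2 | step 8 | cyclobutaniminium triflate, the C7 pyrrolidinium-ylidene analogue of 13 | C=CC[C@@H](O[Si](C)(C)C(C)(C)C)[C@]2(C)[C@@H]3C(=[N+]4CCCC4)[C@H]2C(=C)C[C@H]3C.[O-]S(=O)(=O)C(F)(F)F
F3 | step 9 | methyl 2-{7-[(1R)-1-[(tert-butyldimethylsilyl)oxy]but-3-en-1-yl]-6-hydroxy-4,7-dimethyl-2-methylidenebicyclo[3.1.1]heptan-6-yl}acetate (CH2CO2Me syn to the C9–C11 bridge) | C=CC[C@@H](O[Si](C)(C)C(C)(C)C)[C@]2(C)[C@@H]3[C@@](O)(CC(=O)OC)[C@H]2C(=C)C[C@H]3C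
F4 | step 15 | α-methyl ester, methyl 2-{7-[(1R)-1-[(tert-butyldimethylsilyl)oxy]but-3-en-1-yl]-4,7-dimethyl-2-methylidenebicyclo[3.1.1]heptan-6-yl}propanoate | C=CC[C@@H](O[Si](C)(C)C(C)(C)C)[C@]2(C)[C@@H]3[C@H](C(C)C(=O)OC)[C@H]2C(=C)C[C@H]3C
F5 | step 15 | tertiary bromide, methyl 2-bromo-2-{7-[(1R)-1-[(tert-butyldimethylsilyl)oxy]but-3-en-1-yl]-4,7-dimethyl-2-methylidenebicyclo[3.1.1]heptan-6-yl}propanoate | C=CC[C@@H](O[Si](C)(C)C(C)(C)C)[C@]2(C)[C@@H]3[C@H](C(C)(Br)C(=O)OC)[C@H]2C(=C)C[C@H]3C
F6 | step 15 | seven-membered bromo lactone (O3–C14 ester bond; C6 bearing Br and Me; allyl on C3) | C=CC[C@@H]1[C@]2(C)[C@@H]3[C@H](C(C)(Br)C(=O)O1)[C@H]2C(=C)C[C@H]3C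
F7 | step 15 | lactone keto aldehyde (C5 aldehyde, C11 ketone, bromo lactone as in F6) | O=CC[C@@H]1[C@]2(C)[C@@H]3[C@H](C(C)(Br)C(=O)O1)[C@H]2C(=O)C[C@H]3C
F8 | step 15 | bridged hydroxy lactone (C5–OH; lactone between O3 and C14; C6 as in 26) | OC1C[C@@H]5[C@]2(C)[C@@H]3[C@@H]([C@H]2C(=O)C[C@H]3C)[C@@]1(C)C(=O)O5
F9 | step 15 | bridged keto lactone (C5 ketone; lactone between O3 and C14) | O=C1C[C@@H]5[C@]2(C)[C@@H]3[C@@H]([C@H]2C(=O)C[C@H]3C)[C@@]1(C)C(=O)O5
F10 | step 15 | hydroxy keto ester, methyl 3-hydroxy-2,6,9-trimethyl-5,11-dioxotricyclo[5.4.0.0^{2,8}]undecane-6-carboxylate | O=C1C[C@@H](O)[C@]2(C)[C@@H]3[C@@H]([C@H]2C(=O)C[C@H]3C)[C@@]1(C)C(=O)OC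
F11 | step 19 | phosphonopropionate ester of 24, 6-(acetoxymethyl)-3-[(tert-butyldimethylsilyl)oxy]-2,6,9-trimethyl-11-oxotricyclo[5.4.0.0^{2,8}]undecan-5-yl 2-[bis(2,2,2-trifluoroethoxy)phosphoryl]propanoate | CC(C(=O)O[C@@H]1C[C@@H](O[Si](C)(C)C(C)(C)C)[C@]2(C)[C@@H]3[C@@H]([C@H]2C(=O)C[C@H]3C)[C@@]1(C)COC(C)=O)P(=O)(OCC(F)(F)F)OCC(F)(F)F
A1 | alternative 1 | 6–7-fused keto mesylate (C11 ketone, C7 mesylate, O3, O5 and O14 as silyl ethers) | CS(=O)(=O)O[C@H]1[C@@H]2[C@H](C)CC(=O)C[C@]2(C)[C@H](O[Si](C)(C)C(C)(C)C)C[C@@H](O[Si](C)(C)C(C)(C)C)[C@]1(C)CO[Si](C)(C)C(C)(C)C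
A2 | alternative 2 | cycloundeca-1,7-dienone (C11 ketone, C1=C2 and C7=C8 alkenes, silyl ethers at O3, O5, O14) | C[C@@H]1CC(=O)/C=C(\C)[C@H](O[Si](C)(C)C(C)(C)C)C[C@@H](O[Si](C)(C)C(C)(C)C)[C@](C)(CO[Si](C)(C)C(C)(C)C)/C=C/1
A3 | alternative 3 | bicyclo[4.2.1]nonane α-diazoketone (diazo carbon = C1, C8 bearing the CH(Me)CH2CO2Me chain) | COC(=O)C[C@@H](C)[C@H]1[C@H]2C(=O)C(=[N+]=[N-])[C@]1(C)[C@H](O[Si](C)(C)C(C)(C)C)C[C@@H](O[Si](C)(C)C(C)(C)C)[C@]2(C)CO[Si](C)(C)C(C)(C)C
A4 | alternative 3 | ring-contracted bicyclo[4.1.1]octane C1 methyl ester | COC(=O)C[C@@H](C)[C@H]1[C@H]2[C@@H](C(=O)OC)[C@]1(C)[C@H](O[Si](C)(C)C(C)(C)C)C[C@@H](O[Si](C)(C)C(C)(C)C)[C@]2(C)CO[Si](C)(C)C(C)(C)C
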